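The constants were hidden, so I began from a ratio that needs none: when I divided the rate at which free nucleophile disappears by the rate at which electrophile disappears, time dropped out and left the cost, the free nucleophile lost per electrophile reacted.

| setting | Tuesday's | Saturday's | Friday's | violet | teal |
|---|---|---|---|---|---|
| electrophile | 0.40 M | 0.40 M | 0.40 M | 0.40 M | 0.40 M |
| nucleophile | 1.2 M | 1.2 M | 1.2 M | 1.20 M | 1.20 M |
| free base | 0.33 M | 0.39 M | 0.49 M | 0.320 M | 0.480 M |
| protic impurity | 0.040 M | 0.040 M | 0.040 M | 0.0400 M | 0.0400 M |
| remark | run made earlier | run made earlier | run made earlier |  |  |
| time |  |  |  | 80 min | 80 min |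

- Tuesday's (time / min: electrophile / %, product / %): 5.00: 70.0, 29.4; 15.0: 42.0, 59.5; 25.0: 26.0, 73.7; 40.0: 14.0, 84.6; 60.0: 6.8, 92.9
- Saturday's (time / min: electrophile / %, product / %): 5.00: 69.9, 28.9; 15.0: 41.0, 58.3; 25.0: 26.4, 74.5; 40.0: 15.0, 85.2; 60.0: 7.8, 93.0
- Friday's (time / min: electrophile / %, product / %): 5.00: 70.3, 29.6; 15.0: 41.4, 59.3; 25.0: 24.8, 74.4; 40.0: 15.2, 84.8; 60.0: 8.1, 91.9

(standard deviation of a reading: 0.5 percentage points)

- the analysis behind the earlier runs scatters by 0.5 percentage points, standard deviation
- reactions considered so far: acid set free + free base <-> salt of the base; electrophile + nucleophile -> acid set free + product; protic impurity + free base -> quenched reagent; nucleophile + acid set free <-> protonated nucleophile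

- part of the electrophile that has reacted at the end, violet
- part of the electrophile that has reacted at the end, teal
- what raising the concentration of free base from its lowest to its highest value here does to the part of the electrophile that has reacted (changes below 5 percentage points count as none) (it falls / no change / it rises)

1. Electrophile and nucleophile give product and acid; free base takes up the acid as its salt, or nucleophile takes it up as protonated nucleophile, and the protic impurity quenches some free base. I therefore set up two extremes: free base takes the acid and the cost is one, or nucleophile takes it and the cost is two.

2. For violet and teal I kept the cover 150%: the charged nucleophile over twice the charged electrophile, the share of the electrophile it can pay for at cost two. So the nucleophile was not the limiting reagent, even in the dearer extreme.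

3. With the cost held at one value, I integrated the second-order law and took a rate constant from each reading. The earlier runs agreed about as closely as their scatter of 0.5 percentage points allows, so I averaged them: 70.1% electrophile at 5.00 min and 7.57% at 60.0 min. At cost one the constant sank from 0.0627 /M/min to 0.0461 /M/min; at cost two it held, 0.0666 /M/min and 0.0677 /M/min. I placed the real flask near cost two.

4. My reckoning for 80 min gave 95.9% reacted at cost two and 98.8% at cost one. That gap of 2.9 points is less than 5 points, so I expected no change.

5. The forecast said 95.8% for violet, 96% for teal and no change, on the grounds “because the nucleophile is in threefold excess and protonating it costs little”.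

6. Violet gave 95.9% and teal 96.1%, a change of 0.19 points, so the outcome was no change.

acid set free + free base ⇌ salt of the base, settled at all times (K = 570 /M); electrophile + nucleophile → acid set free + product (k = 0.0650 /M/min); protic impurity + free base → quenched reagent (k = 2.20 /M/min); nucleophile + acid set free ⇌ protonated nucleophile, settled at all times (K = 3600 /M) Violet, with a cover of 150%, kept 39% of its nucleophile free at 80.0 min, a cost of 1.92. A neighbouring flask, violet with 1.6 M of electrophile, has a cover of 37.5%; it reacted further than that, reaching 45.3%, with 0.83% of its nucleophile and 10% of its free base left.

The data come from a simulation for substances that don't exist, and the scatter is random.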